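The isoflavone is cut at C3–C1' and O1–C2, which leads back to a 2'-hydroxychalcone. In one operation thallium(III) moves ring B from the β- to the α-carbon of the enone, and acid then lets the A-ring phenol oxygen close the pyranone ring. The step exploits ring B itself: its C2' oxygen (ortho) and C4' methoxy oxygen (para) stabilise the bridged cation at the migrating carbon C1'. The precursor is the (E)-chalcone with a free A-ring ortho hydroxyl, acid-stable benzyl ethers on the three other phenols, and bromine at C5' as a stand-in for the oxidant-sensitive 1,1-dimethylallyl group, which a γ-selective prenyl coupling installs before hydrogen-free debenzylation.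

Key step: step 4

Remarks on the chemistry (assumptions)
- The target has no stereocentre and no stereogenic double bond. It is a single achiral compound, so no enantiocontrol is needed.
- O1, C2, C3 and C1'–C6' are isoflavone locants (primes = ring B) and are used for the same atoms in the chalcone. "2'-Hydroxychalcone" is used only as the class name for a chalcone with a free phenol ortho to the ketone on ring A.
- Compounds 1, 4 and 8 are assumed to be bought. Compound 4 is otherwise one selective benzylation away from 2,4-dihydroxyacetophenone.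
- Protecting groups: the ring-B oxygens carry benzyl ethers, not acid-labile acetals. An acetal on the C2' oxygen would be lost in the ring-closing acid and free a second phenol that can capture the acetal carbon in a five-membered ring. It would also expose the catechol to Tl(III). Benzyl ethers survive the key step, so its product goes directly into the cross-coupling.

Step 1
Reactants: 1 2,3-dihydroxy-4-methoxybenzaldehyde
Product: 2 5-bromo-2,3-dihydroxy-4-methoxybenzaldehyde
Conditions: NBS (1.0 equiv), MeCN, 0 °C → rt
Reagents that add atoms: N-bromosuccinimide, O=C1CCC(=O)N1Br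
Why: Electrophilic aromatic bromination should go to C5, which is para to the C2 hydroxyl and ortho to the methoxy group, whereas attack at C6 would place the positive charge of the σ-complex on the formyl-bearing carbon.

Step 2
Reactants: 2 5-bromo-2,3-dihydroxy-4-methoxybenzaldehyde
Product: 3 2,3-bis(benzyloxy)-5-bromo-4-methoxybenzaldehyde
Conditions: BnBr (2.4 equiv), K2CO3 (3 equiv), DMF, 60 °C, N2
Reagents that add atoms: benzyl bromide, BrCc1ccccc1
Why: Williamson ether synthesis, in which both phenoxides (including the one hydrogen-bonded to the aldehyde) are alkylated by the reactive benzylic bromide and the aldehyde has no α-hydrogen to interfere.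

Step 3
Reactants: 3 2,3-bis(benzyloxy)-5-bromo-4-methoxybenzaldehyde; 4 1-[4-(benzyloxy)-2-hydroxyphenyl]ethan-1-one
Product: 5 (E)-1-[4-(benzyloxy)-2-hydroxyphenyl]-3-[2,3-bis(benzyloxy)-5-bromo-4-methoxyphenyl]prop-2-en-1-one
Conditions: KOH (50 % aq.), EtOH–THF, rt; then cold 1 M HCl
Reagents that add atoms: none
Why: Claisen–Schmidt (crossed aldol) condensation, in which only ketone 4 can enolise and only aldehyde 3 is a good acceptor, E1cB dehydration gives the conjugated and thermodynamically preferred E-alkene, and benzyl ethers and the aryl bromide are inert to hydroxide.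

Step 4
Reactants: 5 (E)-1-[4-(benzyloxy)-2-hydroxyphenyl]-3-[2,3-bis(benzyloxy)-5-bromo-4-methoxyphenyl]prop-2-en-1-one
Product: 7 5'-bromo-7,2',3'-tris(benzyloxy)-4'-methoxyisoflavone, via β-keto dimethyl acetal 6 (not isolated)
Conditions: Tl(NO3)3·3H2O (1.1 equiv), MeOH–HC(OMe)3–CH2Cl2, rt; filter TlNO3; then conc. HCl (to ca. 1 M), MeOH–THF, 55 °C
Reagents that add atoms: methanol, CO (its two methoxy groups stand in intermediate 6 only and are lost again on ring closure)
Why: Tl(III) adds to the enone alkene at the α-carbon while methanol adds at the benzylic β-carbon; as Tl(I) departs, ring B shifts from the β- to the α-carbon through a phenonium ion that the C2' and C4' oxygens stabilise, and a second methanol caps the resulting oxocarbenium ion to give acetal 6 with the C3–C1' bond in place. This is the known thallium(III) oxidative rearrangement of 2'-hydroxychalcones, the laboratory counterpart of the biosynthetic aryl shift. Acid then re-ionises the acetal and the A-ring phenol oxygen closes the pyranone ring on that carbon (6-exo-trig onto the oxocarbenium ion, forming O1–C2), after which loss of methanol gives the C2=C3 bond. No stereocentre is formed in 7, since the one carbon that is stereogenic in 6 becomes sp2. The step needs aryl migration to outpace displacement of thallium by the A-ring phenol (aurone pathway) and a second oxidation; the two oxygen donors on ring B, bromine in place of the alkene that Tl(III) would attack, and only 1.1 equiv of oxidant serve this. It also needs O1 to be the only oxygen that can reach C2, which the acid-stable benzyl ether on the C2' oxygen secures, and the same ethers keep the catechol away from the oxidant.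

Step 5
Reactants: 7 5'-bromo-7,2',3'-tris(benzyloxy)-4'-methoxyisoflavone; 8 prenylboronic acid pinacol ester
Product: 9 7-(benzyloxy)-3-[2,3-bis(benzyloxy)-4-methoxy-5-(2-methylbut-3-en-2-yl)phenyl]-4H-chromen-4-one
Conditions: 8 (1.5 equiv), Pd(OAc)2 (5 mol %), 1,1'-bis(di-tert-butylphosphino)ferrocene (6 mol %), K3PO4 (3 equiv, aq.), THF, 50 °C, degassed
Reagents that add atoms: none
Why: γ-Selective Suzuki–Miyaura coupling of an allylboronate, in which SE2' transmetalation places palladium on the dimethyl-substituted carbon and a bulky, chelating, electron-rich phosphine drives reductive elimination before the allyl group can slip to the prenyl isomer, so the 1,1-dimethylallyl arene should result.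

Step 6
Reactants: 9 7-(benzyloxy)-3-[2,3-bis(benzyloxy)-4-methoxy-5-(2-methylbut-3-en-2-yl)phenyl]-4H-chromen-4-one
Product: 10 3-[2,3-dihydroxy-4-methoxy-5-(2-methylbut-3-en-2-yl)phenyl]-7-hydroxy-4H-chromen-4-one (target)
Conditions: BCl3 (1 M in CH2Cl2, 6 equiv), pentamethylbenzene (9 equiv), CH2Cl2, −78 °C (→ −40 °C if needed); MeOH quench
Reagents that add atoms: none
Why: Lewis-acid debenzylation of aryl benzyl ethers with a non-basic cation scavenger, in which the benzylic C–O bonds ionise far more readily than the methyl C–O bond, pentamethylbenzene traps the benzyl cations, and at −78 °C neither the monosubstituted alkene nor the chromone should react, while no hydrogen is used that could saturate the alkene.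

Compound list
1 | 2,3-dihydroxy-4-methoxybenzaldehyde | COc1ccc(C=O)c(O)c1O | starting material
2 | 5-bromo-2,3-dihydroxy-4-methoxybenzaldehyde | COc1c(Br)cc(C=O)c(O)c1O | intermediate
3 | 2,3-bis(benzyloxy)-5-bromo-4-methoxybenzaldehyde | COc1c(Br)cc(C=O)c(OCc2ccccc2)c1OCc1ccccc1 | intermediate
4 | 1-[4-(benzyloxy)-2-hydroxyphenyl]ethan-1-one (4'-benzyloxy-2'-hydroxyacetophenone) | CC(=O)c1ccc(OCc2ccccc2)cc1O | starting material
5 | (E)-1-[4-(benzyloxy)-2-hydroxyphenyl]-3-[2,3-bis(benzyloxy)-5-bromo-4-methoxyphenyl]prop-2-en-1-one | O=C(/C=C/c1cc(Br)c(OC)c(OCc2ccccc2)c1OCc1ccccc1)c1ccc(OCc2ccccc2)cc1O | intermediate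
6 | 1-[4-(benzyloxy)-2-hydroxyphenyl]-2-[2,3-bis(benzyloxy)-5-bromo-4-methoxyphenyl]-3,3-dimethoxypropan-1-one (racemic, not isolated) | COC(OC)C(C(=O)c1ccc(OCc2ccccc2)cc1O)c1cc(Br)c(OC)c(OCc2ccccc2)c1OCc1ccccc1 | intermediate
7 | 7-(benzyloxy)-3-[2,3-bis(benzyloxy)-5-bromo-4-methoxyphenyl]-4H-chromen-4-one (5'-bromo-7,2',3'-tris(benzyloxy)-4'-methoxyisoflavone) | COc1c(Br)cc(-c2coc3cc(OCc4ccccc4)ccc3c2=O)c(OCc2ccccc2)c1OCc1ccccc1 | intermediate
8 | prenylboronic acid pinacol ester (4,4,5,5-tetramethyl-2-(3-methylbut-2-en-1-yl)-1,3,2-dioxaborolane) | CC(C)=CCB1OC(C)(C)C(C)(C)O1 | starting material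
9 | 7-(benzyloxy)-3-[2,3-bis(benzyloxy)-4-methoxy-5-(2-methylbut-3-en-2-yl)phenyl]-4H-chromen-4-one | COc1c(C(C)(C)C=C)cc(-c2coc3cc(OCc4ccccc4)ccc3c2=O)c(OCc2ccccc2)c1OCc1ccccc1 | intermediate
10 | 3-[2,3-dihydroxy-4-methoxy-5-(2-methylbut-3-en-2-yl)phenyl]-7-hydroxy-4H-chromen-4-one | C=CC(C)(C)c1cc(-c2coc3cc(O)ccc3c2=O)c(O)c(O)c1OC | target

Total step count: 6
Longest linear sequence: 6 steps (1 → 2 → 3 → 5 → 7 → 9 → 10); 4 and 8 enter as purchased partners.

Steps most likely to fail

Step 4. The aryl shift may be slow, because bromine and the C3' benzyloxy group push the C4' methoxy group out of conjugation. The A-ring phenol could then displace thallium at the α-carbon (aurone pathway), or a second oxidation could set in. The fallback sets out from 5 and comes back at 7, and it blocks the phenol before the oxidation so that the shift has no intramolecular rival. Acetylation (Ac2O, pyridine) should give 5-(benzyloxy)-2-{(E)-3-[2,3-bis(benzyloxy)-5-bromo-4-methoxyphenyl]prop-2-enoyl}phenyl acetate F1. The iodine(III) variant of the rearrangement (PhI(OAc)2, p-TsOH, MeOH–HC(OMe)3, rt) should convert it into 5-(benzyloxy)-2-{2-[2,3-bis(benzyloxy)-5-bromo-4-methoxyphenyl]-3,3-dimethoxypropanoyl}phenyl acetate F2. HCl in MeOH at reflux should then remove the acetate and close the ring to 7.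

Step 5. The allylpalladium intermediate may isomerise (σ–π–σ) before reductive elimination and give the linear prenyl isomer, or the bromide may be reduced if C–C bond formation at the congested quaternary carbon is slow. The fallback sets out from 7 and comes back at 9, and it builds the quaternary carbon by enolate arylation, where no allyl isomerisation is possible. Pd-catalysed α-arylation of isobutyraldehyde (Pd(OAc)2, rac-BINAP, Cs2CO3, dioxane, 80 °C) should give 2-{3,4-bis(benzyloxy)-5-[7-(benzyloxy)-4-oxo-4H-chromen-3-yl]-2-methoxyphenyl}-2-methylpropanal F3. Wittig methylenation (Ph3P=CH2, THF, −78 → 0 °C, slight excess only) should then give 9.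

Step 6. The HCl/BCl3 couple may protonate the terminal alkene or attack the electron-rich ring at the carbon bearing the side chain, causing loss or rearrangement of the 1,1-dimethylallyl group. Boron chelation may also cleave the C4' methyl ether. The fallback sets out from 7 and comes back at 10, and it exchanges the protecting groups before the alkene exists. BCl3 with pentamethylbenzene on 7 should give 3-(5-bromo-2,3-dihydroxy-4-methoxyphenyl)-7-hydroxy-4H-chromen-4-one F4. MOMCl and i-Pr2NEt in DMF should give 3-[5-bromo-4-methoxy-2,3-bis(methoxymethoxy)phenyl]-7-(methoxymethoxy)-4H-chromen-4-one F5. Coupling with 8 under the conditions of step 5 should give 3-[4-methoxy-2,3-bis(methoxymethoxy)-5-(2-methylbut-3-en-2-yl)phenyl]-7-(methoxymethoxy)-4H-chromen-4-one F6. Dilute HCl in MeOH at 45 °C should then remove the acetals without touching the alkene, which has no neighbouring free hydroxyl, and give 10.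

Further compounds
F1 | step 4 | 5-(benzyloxy)-2-{(E)-3-[2,3-bis(benzyloxy)-5-bromo-4-methoxyphenyl]prop-2-enoyl}phenyl acetate | CC(=O)Oc1cc(OCc2ccccc2)ccc1C(=O)/C=C/c1cc(Br)c(OC)c(OCc2ccccc2)c1OCc1ccccc1
F2 | step 4 | 5-(benzyloxy)-2-{2-[2,3-bis(benzyloxy)-5-bromo-4-methoxyphenyl]-3,3-dimethoxypropanoyl}phenyl acetate (racemic) | CC(=O)Oc1cc(OCc2ccccc2)ccc1C(=O)C(C(OC)OC)c1cc(Br)c(OC)c(OCc2ccccc2)c1OCc1ccccc1
F3 | step 5 | 2-{3,4-bis(benzyloxy)-5-[7-(benzyloxy)-4-oxo-4H-chromen-3-yl]-2-methoxyphenyl}-2-methylpropanal | COc1c(C(C)(C)C=O)cc(-c2coc3cc(OCc4ccccc4)ccc3c2=O)c(OCc2ccccc2)c1OCc1ccccc1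
F4 | step 6 | 3-(5-bromo-2,3-dihydroxy-4-methoxyphenyl)-7-hydroxy-4H-chromen-4-one | COc1c(Br)cc(-c2coc3cc(O)ccc3c2=O)c(O)c1O
F5 | step 6 | 3-[5-bromo-4-methoxy-2,3-bis(methoxymethoxy)phenyl]-7-(methoxymethoxy)-4H-chromen-4-one | COCOc1ccc2c(c1)occ(-c1cc(Br)c(OC)c(OCOC)c1OCOC)c2=O
F6 | step 6 | 3-[4-methoxy-2,3-bis(methoxymethoxy)-5-(2-methylbut-3-en-2-yl)phenyl]-7-(methoxymethoxy)-4H-chromen-4-one | COCOc1ccc2c(c1)occ(-c1cc(C(C)(C)C=C)c(OC)c(OCOC)c1OCOC)c2=O
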